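## Analysis of the target

The target 24 is a B-type proanthocyanidin dimer. An upper epiafzelechin unit (rings A, C, B; ring B is 4-hydroxyphenyl) is bonded through C4 to C8' of a lower epicatechin unit (rings D, F, E; ring E is a catechol). It has five stereocentres, C2, C3 and C4 in ring C and C2' and C3' in ring F, all R. In each pyran the aryl group and the hydroxyl are cis, and ring D on C4 is trans to the C3 hydroxyl (4β). Seven phenols and two secondary alcohols are free. Rings A and D are phloroglucinol-type and easily oxidised, the C4–C8' bond can ionise in acid, and C2 and C2' can epimerise in base once the para phenols of rings B and E are free. Three features make the synthesis hard: C4 is a methine that carries two almost identical 2,4,6-trioxygenated aryl groups (rings A and D differ only at C4a'), ring D is hexasubstituted with a 4→8 and not a 4→6 pattern, and both pyrans have the less stable 2,3-cis arrangement. The strategy rests on the fact that C2/C3 and C2'/C3' share the 2R,3R cis pattern and that each O1–C2 (O1'–C2') bond lies next to an aromatic ring. Each pair of centres can therefore come from a cis-epoxide opened at the benzylic carbon by the ortho phenol with inversion, and each cis-epoxide from a Z-aryl alkene. Both alkenes hang on ring D (one through the C4 methine, one through the C4' methylene), so one chiral oxidant can set four centres in one operation.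

## Retrosynthetic reasoning

**24 back to 22 (no skeletal bond cut).** The free polyphenol is the most sensitive compound of the route, so the five benzyl ethers of 23 are removed last by hydrogenolysis. Before that, the two sulfonates on the para oxygens of rings B and E are cleaved from 22. Benzyl ethers tolerate the strong base this needs; free phenols would not.

**22 back to 20 and 18 (O1'–C2' of ring F, then O1–C2 of ring C).** Both aryl ether bonds are cut at the benzylic carbons. In the forward sense an ortho phenol opens a cis-oxirane 6-endo with inversion, which gives the 2,3-cis pyran directly. One point needs care: the ring D oxygen O1' is ortho to both side chains and could open either oxirane, whereas the ring A oxygen O1 reaches only the upper one. The two phenols therefore cannot be released together. O1 carries a silyl ether and is freed first (ring C, step 14); O1' carries an acetate that acidic fluoride does not touch and is freed second (ring F, step 15), when only the lower oxirane is left.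

**18 back to 17 (C2–O, C3–O, C2'–O, C3'–O).** The four C–O bonds of the two oxiranes are cut together. This leads to the Z,Z-diene 17, whose only stereocentre is C4. The forward reaction must deliver oxygen to the same face of two remote Z-aryl alkenes and keep their geometry. Each para oxygen of rings B and E is a sulfonate, because a para oxygen lone pair is what makes an aryl oxirane ionise. The meta oxygen of ring E does not conjugate with the benzylic carbon and stays a benzyl ether, so ring E is not made so electron-poor that the later benzylic ring opening loses its bias.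

**17 back to 14 (two alkynes, two protecting groups).** Both Z-alkenes come from alkynes by syn semi-hydrogenation of 16. The phenols of 14 are told apart by crowding: the ring A phenol has one ortho substituent and takes the bulky silyl group (15), and the ring D phenol has two and takes the small acetyl group (16).

**14 back to 12 and 9 (C4–C8').** This bond is cut because it is the only place where rings A and D differ in reactivity. Ring A becomes the electrophile (ortho-quinone methide 13, formed from 12), and ring D the nucleophile (phenol 9). A chiral Brønsted acid that binds both partners chooses the face of a planar carbon bearing H and alkynyl, so it never has to distinguish ring A from ring D. The phenol of 9 directs attack to its free ortho carbon, C8'; the other ortho position already carries the side chain, which secures the 4→8 pattern. Alkynes are kept at this stage because they are slim, do not isomerise and later give Z geometry.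

**12 and 9 back to 3, 11 and 6 (aryl–alkyne bonds; C4'–O).** Both halves come from one propargylic alcohol, 3. Cross-coupling with iodide 11 gives 12, in which the carbinol carbon becomes C4. Cross-coupling with bromide 6 gives 7, and removal of the benzylic hydroxyl gives 9, in which the same carbon becomes C4'. The sulfonated rings enter only after the organomagnesium step, which they might not survive.

**3, 6 and 11 back to 1, 4 and 10.** Alcohol 3 comes from aldehyde 2 by ethynyl addition, and 2 from 1 by twofold O-benzylation. Bromide 6 comes from 4 by para bromination (5) and sulfonylation. Iodide 11 comes from 10 by sulfonylation.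

## Alternatives that were turned down

**Alternative 1:** Ring C is cut across four bonds. O1–C8a and C4–C4a go back to an aryne that stands for ring A; C4 goes back to a formyl carbon on C8' of a finished lower unit; C3–C4 and O1–C2 go back to an aryl enol ether. In the forward step a fluoride source frees the aryne, the carbonyl group adds across it to a benzoxete, this opens to the ortho-quinone methide, and a hetero-Diels–Alder reaction with the enol ether closes ring C as the C2 methyl ketal A1.
- For: four bonds around the crowded C4 form in one flask; the lower unit can be a protected epicatechin, so C2' and C3' need no synthesis; the benzyloxy group beside the aryne polarises it so that oxygen ends on C8a; the two ring oxygens need no differentiation. On convergence this plan is stronger than the chosen one.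
- Against: the face on which C4 forms would have to be dictated by C2' and C3', five bonds away on the far side of ring D, so a 4α/4β mixture is to be expected. C2 is still a ketal, and its reduction depends on the competing influence of the C3 and C4 substituents. The aryne–carbonyl insertion normally needs the carbonyl partner in excess, and here that partner is the precious lower unit.
- Comparison: the chosen route is longer to its flat precursor but controls every centre by a catalyst and not by remote induction.

**Alternative 2:** Only O1–C2 is cut, at a stage where C4 carries two identical masked trioxygenated aryl groups and the molecule holds a single cis-epoxide. In the forward step acidic fluoride frees both phenols, and one of the two diastereotopic aryl groups opens the epoxide with inversion. Ring C closes and C4 becomes a stereocentre in the same event, giving A2.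
- For: no enantioselective C–C bond formation is needed for C4, and the symmetric precursor is cheap. On the C4 problem this plan is stronger than the chosen one, which needs an asymmetric Friedel–Crafts step.
- Against: which aryl group closes is decided only by a small conformational preference in a half-chair transition state, and this may not favour 4β. The lower unit must then be grown on the free phenol ring of A2: C-functionalisation with the 4→8/4→6 choice still open, a second Z-alkene, a second epoxidation and a second closure, all on a compound that already holds three stereocentres.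
- Comparison: the chosen strategy uses the oxidation catalyst once for both units and fixes the substitution pattern of ring D before any stereocentre exists.

**Alternative 3:** Ring D itself is disconnected at C8'–C8a' and C6'–C7'. This goes back to a cyclobutenone bearing the finished upper flavan and a siloxyalkyne bearing the C4'–C3'–C2' chain with ring E. On heating, the cyclobutenone opens to a vinylketene, this adds to the siloxyalkyne, and a second ring opening, 6π closure and tautomerisation give ring D as phenol A3 with O1' free beside a ketone chain.
- For: the hexasubstituted ring D is built with an unambiguous pattern, so the 4→8 question does not arise. This is stronger than the chosen route, where the pattern depends on ortho direction by the phenol of 9. The union is late and convergent, and no epoxide is carried.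
- Against: both partners are advanced chiral fragments with their own multistep syntheses. The centre α to the aryl ketone is configurationally labile at the temperature of the benzannulation. C2' must still be set by closing the phenol onto the ketone and reducing the cyclic oxocarbenium ion, where the cis outcome is not assured.
- Comparison: the benzannulation creates no stereocentre, whereas the chosen key step creates four from a precursor that has one.

Key step: step 13

Assumption: the sense of induction of the phosphoric acid in step 9 cannot be predicted for this pair of partners; the (R) acid is written, and if the first run gives the antipode of 14 the (S) acid is used with no other change.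

Remark: the CIP descriptor at C4 follows the protecting groups (R in 14, 19, 20 and 22–24; S in 15–18 and 21) although the spatial arrangement is the same throughout.

## Route

Step 1
Reactants: 1 2,4,6-trihydroxybenzaldehyde
Product: 2 2,4-bis(benzyloxy)-6-hydroxybenzaldehyde
Conditions: BnBr (2.1 equiv), K2CO3, DMF, 0 °C to rt
Reagents that add atoms: benzyl bromide, BrCc1ccccc1
Why: Williamson ether synthesis; the para hydroxyl and one ortho hydroxyl are alkylated, while the last ortho hydroxyl is held in a hydrogen bond to the formyl group and should be left by two equivalents of halide.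

Step 2
Reactants: 2 2,4-bis(benzyloxy)-6-hydroxybenzaldehyde
Product: 3 rac-1-[2,4-bis(benzyloxy)-6-hydroxyphenyl]prop-2-yn-1-ol
Conditions: HC≡CMgBr (3.5 equiv), THF, 0 °C to rt; aq. NH4Cl
Reagents that add atoms: ethynylmagnesium bromide, C#C[Mg]Br
Why: Grignard 1,2-addition; the first equivalent forms the magnesium phenoxide, which chelates and activates the formyl group. The carbinol centre is racemic, which does not matter because it is reduced away in step 6 and made planar in step 9.

Step 3
Reactants: 4 2-(benzyloxy)phenol
Product: 5 2-(benzyloxy)-4-bromophenol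
Conditions: NBS (1.0 equiv), MeCN, −20 to 0 °C
Reagents that add atoms: N-bromosuccinimide, BrN1C(=O)CCC1=O
Why: Electrophilic aromatic bromination; the free hydroxyl is the strongest director and its para position is the least hindered, so bromine should enter para to OH.

Step 4
Reactants: 5 2-(benzyloxy)-4-bromophenol
Product: 6 2-(benzyloxy)-4-bromophenyl methanesulfonate
Conditions: MsCl, Et3N, CH2Cl2, 0 °C
Reagents that add atoms: methanesulfonyl chloride, CS(=O)(=O)Cl
Why: Sulfonylation of the phenol; this oxygen ends para to the benzylic carbon C2' of ring E, and the sulfonate removes its donor ability.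

Step 5
Reactants: 3 rac-1-[2,4-bis(benzyloxy)-6-hydroxyphenyl]prop-2-yn-1-ol; 6 2-(benzyloxy)-4-bromophenyl methanesulfonate
Product: 7 rac-2-(benzyloxy)-4-{3-[2,4-bis(benzyloxy)-6-hydroxyphenyl]-3-hydroxyprop-1-yn-1-yl}phenyl methanesulfonate
Conditions: Pd(PhCN)2Cl2 (3 mol%), [HP(t-Bu)3]BF4 (6 mol%), CuI (2 mol%), i-Pr2NH, 1,4-dioxane, rt
Reagents that add atoms: none
Why: Sonogashira coupling; the bulky electron-rich phosphine lets zerovalent palladium insert into the aryl bromide at room temperature, and the aryl sulfonate does not react. The mild temperature should keep the propargylic alcohol from base-induced isomerisation to an enone and the phenol from adding to the alkyne.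

Step 6
Reactants: 7 rac-2-(benzyloxy)-4-{3-[2,4-bis(benzyloxy)-6-hydroxyphenyl]-3-hydroxyprop-1-yn-1-yl}phenyl methanesulfonate
Product: 9 2-(benzyloxy)-4-{3-[2,4-bis(benzyloxy)-6-hydroxyphenyl]prop-1-yn-1-yl}phenyl methanesulfonate, via ortho-quinone methide 8 (not isolated)
Conditions: Et3SiH (10 equiv), TFA (5 equiv), CH2Cl2, −40 to −10 °C, slow addition of 7
Reagents that add atoms: none
Why: Ionic hydrogenation; acid turns the ortho-hydroxybenzylic alcohol into 8 (in its protonated form a cation stabilised by three oxygens), and the silane delivers hydride to the benzylic carbon, which becomes C4'. The acceptor-substituted aryl alkyne keeps positive charge off the distal alkyne carbon, so no allene should form, and excess silane with slow addition should outrun C-alkylation of the electron-rich ring.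

Step 7
Reactants: 10 4-iodophenol
Product: 11 4-iodophenyl methanesulfonate
Conditions: MsCl, Et3N, CH2Cl2, 0 °C
Reagents that add atoms: methanesulfonyl chloride, CS(=O)(=O)Cl
Why: Sulfonylation of the phenol; the sulfonate masks the para oxygen of ring B as a non-donor.

Step 8
Reactants: 3 rac-1-[2,4-bis(benzyloxy)-6-hydroxyphenyl]prop-2-yn-1-ol; 11 4-iodophenyl methanesulfonate
Product: 12 rac-4-{3-[2,4-bis(benzyloxy)-6-hydroxyphenyl]-3-hydroxyprop-1-yn-1-yl}phenyl methanesulfonate
Conditions: PdCl2(PPh3)2 (2 mol%), CuI (4 mol%), Et3N, THF, rt
Reagents that add atoms: none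
Why: Sonogashira coupling of an aryl iodide at room temperature; free phenol and propargylic alcohol are tolerated under these basic, non-ionising conditions.

Step 9
Reactants: 12 rac-4-{3-[2,4-bis(benzyloxy)-6-hydroxyphenyl]-3-hydroxyprop-1-yn-1-yl}phenyl methanesulfonate; 9 2-(benzyloxy)-4-{3-[2,4-bis(benzyloxy)-6-hydroxyphenyl]prop-1-yn-1-yl}phenyl methanesulfonate
Product: 14 bisphenol bis-alkyne with C4 (R) bearing ring A [2,4-bis(benzyloxy)-6-hydroxyphenyl] and ring D [4,6-bis(benzyloxy)-2-hydroxy-3-(3-arylprop-2-ynyl)phenyl], via ortho-quinone methide 13 (not isolated)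
Conditions: (R)-3,3'-bis(2,4,6-triisopropylphenyl)-BINOL hydrogen phosphate (10 mol%), 9 (2 equiv), 4 Å MS, CH2Cl2, −20 °C, 12 added over 6 h
Reagents that add atoms: none
Why: Friedel–Crafts alkylation of a phenol by an ortho-quinone methide generated in situ, a known reaction type for chiral BINOL phosphoric acids. The acid dehydrates 12 to 13 and then holds the carbonyl oxygen of 13 and the hydroxyl of 9 in one hydrogen-bonded assembly, so that C8' (ortho to the phenol; the other ortho carbon is blocked) attacks one face of the methide carbon and sets C4, the choice being between H and alkynyl at a planar carbon. Slow addition of 12 to excess 9 should limit self-condensation of 12.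

Step 10
Reactants: 14 bisphenol bis-alkyne (C4 R)
Product: 15 ring A mono(tert-butyldimethylsilyl) ether of 14 (O1 silylated; ring D phenol free; C4 S by CIP)
Conditions: TBSCl (1.1 equiv), imidazole, DMF, −20 to 0 °C
Reagents that add atoms: tert-butyldimethylsilyl chloride, CC(C)(C)[Si](C)(C)Cl
Why: Silyl ether formation; the ring A phenol has one ortho substituent and the ring D phenol two, so the bulky chlorosilane at low temperature should take the ring A oxygen.

Step 11
Reactants: 15 ring A mono(tert-butyldimethylsilyl) ether of 14
Product: 16 bis-alkyne with O1 silylated and O1' acetylated (C4 S by CIP)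
Conditions: Ac2O, pyridine, DMAP (cat.), CH2Cl2, rt
Reagents that add atoms: acetic anhydride, CC(=O)OC(C)=O
Why: DMAP-catalysed acetylation; the small acyl group reaches the di-ortho-substituted ring D oxygen and gives a mask that acidic fluoride does not remove.

Step 12
Reactants: 16 bis-alkyne with O1 silylated and O1' acetylated
Product: 17 (Z,Z)-diene (C4 S by CIP; both styrenes Z)
Conditions: H2 (1 atm), Pd/CaCO3 poisoned with Pb(OAc)2 (Lindlar catalyst), quinoline, EtOAc, rt, stopped at 2 equiv H2
Reagents that add atoms: none
Why: Lindlar semi-hydrogenation; syn delivery of hydrogen on the poisoned surface gives both Z-alkenes, and benzyl ethers, aryl sulfonates, the acetate and the silyl ether are inert under these conditions.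

Step 13
Reactants: 17 (Z,Z)-diene
Product: 18 bis(cis-oxirane) (upper oxirane: benzylic C2 S and C3 R; lower oxirane: benzylic C2' S and C3' R; C4 S by CIP)
Conditions: (S,S)-N,N'-bis(3,5-di-tert-butylsalicylidene)-1,2-cyclohexanediaminomanganese chloride (20 mol%), mCPBA (4 equiv), NMO (10 equiv), CH2Cl2, −78 °C
Reagents that add atoms: m-chloroperbenzoic acid, OOC(=O)c1cccc(Cl)c1
Why: Jacobsen–Katsuki epoxidation in its low-temperature anhydrous form, the known reaction of (salen)manganese catalysts with cis-beta-substituted styrenes, here used twice on one substrate; the peracid, buffered by NMO, turns the chloride of trivalent manganese into the oxo species of pentavalent manganese, which transfers oxygen to each Z-styrene. The alkene approaches side-on with both substituents turned away from the salen plane, and the ligand sorts the conjugating aryl group from the sp3 substituent; both alkenes have the same aryl/alkyl sense, so both should receive oxygen on the same face and give the benzylic-S cis-oxiranes that cis-beta-alkylstyrenes give with the (S,S) catalyst. Each oxirane closes in two events: the C–O bond to the non-benzylic carbon (C3, C3') forms first, then the benzylic radical collapses 3-exo onto oxygen (C2–O, C2'–O). C3 and C3' are therefore set by the catalyst alone, and C2 and C2' by the catalyst together with retention of the Z geometry. The step needs the same facial sense at two remote alkenes, no rotation before ring closure, and oxidation of the alkenes in preference to the oxygenated rings and the benzylic C–H bonds. The first rests on the catalyst: allylic 1,3-strain holds C4–H in the plane of the upper alkene and places rings A and D on opposite faces, which are shielded almost equally, so the substrate has little bias of its own. The second is served by −78 °C and by the sulfonate on each para oxygen, which removes the donor that would lengthen the life of a benzylic radical or cation; the third by the acetate and sulfonates, which lower the electron density of rings D, B and E, and by the temperature, at which uncatalysed peracid reactions are negligible.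

Step 14
Reactants: 18 bis(cis-oxirane)
Product: 20 (2R,3R,4R)-5,7-bis(benzyloxy)-2-[4-(mesyloxy)phenyl]flavan-3-ol carrying on C4 the ring D aryl with O1' acetate and the intact lower cis-oxirane, via phenol 19 (not isolated)
Conditions: HF·pyridine, pyridine, THF, 0 °C to rt
Reagents that add atoms: none
Why: Fluoride cleaves the aryl silyl ether to phenol 19, whose oxygen opens the acid-activated upper oxirane at benzylic C2 in a 6-endo SN2 process with inversion and closes ring C as the 2,3-cis pyran (C2 R; C3 keeps its oxygen and is R). Attack at C3 is blocked by the neighbouring C4 methine, the ring D oxygen is still acetylated and cannot compete, and the lower oxirane has no free neighbouring nucleophile and a sulfonated aryl group, so it should survive the buffered reagent.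

Step 15
Reactants: 20 upper flavan-3-ol with O1' acetate and lower cis-oxirane
Product: 22 5,7-di-O-benzyl-4'-O-mesyl-epiafzelechin-(4β→8)-5,7,3'-tri-O-benzyl-4'-O-mesyl-epicatechin, via phenol 21 (not isolated)
Conditions: N2H4·H2O (3 equiv), THF/MeOH, 0 °C; then CSA (10 mol%), CH2Cl2/(CF3)2CHOH (4:1), 0 °C
Reagents that add atoms: none
Why: Hydrazinolysis removes the aryl acetate under neutral conditions; acid in a strongly hydrogen-bond-donating medium then activates the remaining oxirane, and O1' opens it at benzylic C2' (6-endo, inversion), closing ring F as the 2,3-cis pyran (C2' R, C3' R). The fluorinated alcohol should favour the benzylic pathway over 5-exo attack at C3', and the para sulfonate keeps the opening SN2-like so that no trans isomer should arise.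

Step 16
Reactants: 22 penta-O-benzyl di-O-mesyl dimer
Product: 23 5,7-di-O-benzyl-epiafzelechin-(4β→8)-5,7,3'-tri-O-benzyl-epicatechin
Conditions: LiN(i-Pr)2 (8 equiv), THF, −78 to 0 °C; aq. NH4Cl under argon
Reagents that add atoms: none
Why: Cleavage of aryl methanesulfonates by lithium diisopropylamide; deprotonation of the S-methyl group and loss of sulfene (E1cB) releases the phenoxides. The two alkoxides form first and should shield the neighbouring C–H bonds from the base, and benzyl ethers are inert.

Step 17
Reactants: 23 penta-O-benzyl dimer
Product: 24 (-)-epiafzelechin-(4β→8)-(-)-epicatechin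
Conditions: H2 (1 atm), Pd(OH)2/C, THF/MeOH, rt
Reagents that add atoms: none
Why: Hydrogenolysis of the five benzyl ethers; no acid or base is present, so the C4–C8' bond and the 2,3-cis centres should not be at risk.

## Compound list

1 | 2,4,6-trihydroxybenzaldehyde | O=Cc1c(O)cc(O)cc1O | starting material
2 | 2,4-bis(benzyloxy)-6-hydroxybenzaldehyde | O=Cc1c(O)cc(OCc2ccccc2)cc1OCc1ccccc1 | intermediate
3 | rac-1-[2,4-bis(benzyloxy)-6-hydroxyphenyl]prop-2-yn-1-ol | OC(C#C)c1c(O)cc(OCc2ccccc2)cc1OCc1ccccc1 | intermediate
4 | 2-(benzyloxy)phenol | Oc1ccccc1OCc1ccccc1 | starting material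
5 | 2-(benzyloxy)-4-bromophenol | Oc1ccc(Br)cc1OCc1ccccc1 | intermediate
6 | 2-(benzyloxy)-4-bromophenyl methanesulfonate | CS(=O)(=O)Oc1ccc(Br)cc1OCc1ccccc1 | intermediate
7 | rac-2-(benzyloxy)-4-{3-[2,4-bis(benzyloxy)-6-hydroxyphenyl]-3-hydroxyprop-1-yn-1-yl}phenyl methanesulfonate | OC(C#Cc1ccc(OS(C)(=O)=O)c(OCc2ccccc2)c1)c1c(O)cc(OCc2ccccc2)cc1OCc1ccccc1 | intermediate
8 | 2-(benzyloxy)-4-{3-[2,4-bis(benzyloxy)-6-oxocyclohexa-2,4-dien-1-ylidene]prop-1-yn-1-yl}phenyl methanesulfonate (ortho-quinone methide, alkylidene geometry not defined) | O=C1C=C(OCc2ccccc2)C=C(OCc2ccccc2)C1=CC#Cc1ccc(OS(C)(=O)=O)c(OCc2ccccc2)c1 | intermediate (not isolated)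
9 | 2-(benzyloxy)-4-{3-[2,4-bis(benzyloxy)-6-hydroxyphenyl]prop-1-yn-1-yl}phenyl methanesulfonate | Oc1cc(OCc2ccccc2)cc(OCc2ccccc2)c1CC#Cc1ccc(OS(C)(=O)=O)c(OCc2ccccc2)c1 | intermediate
10 | 4-iodophenol | Oc1ccc(I)cc1 | starting material
11 | 4-iodophenyl methanesulfonate | CS(=O)(=O)Oc1ccc(I)cc1 | intermediate
12 | rac-4-{3-[2,4-bis(benzyloxy)-6-hydroxyphenyl]-3-hydroxyprop-1-yn-1-yl}phenyl methanesulfonate | OC(C#Cc1ccc(OS(C)(=O)=O)cc1)c1c(O)cc(OCc2ccccc2)cc1OCc1ccccc1 | intermediate
13 | 4-{3-[2,4-bis(benzyloxy)-6-oxocyclohexa-2,4-dien-1-ylidene]prop-1-yn-1-yl}phenyl methanesulfonate (ortho-quinone methide, alkylidene geometry not defined) | O=C1C=C(OCc2ccccc2)C=C(OCc2ccccc2)C1=CC#Cc1ccc(OS(C)(=O)=O)cc1 | intermediate (not isolated)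
14 | bisphenol bis-alkyne, C4 (R): C4 bears H, the 2-[4-(mesyloxy)phenyl]ethynyl group, ring A and ring D, both phenols free | CS(=O)(=O)Oc1ccc(C#C[C@H](c3c(O)cc(OCc5ccccc5)cc3OCc5ccccc5)c3c(OCc5ccccc5)cc(OCc5ccccc5)c(CC#Cc4ccc(OS(C)(=O)=O)c(OCc5ccccc5)c4)c3O)cc1 | intermediate
15 | 14 with the ring A phenol as tert-butyldimethylsilyl ether, C4 (S) by CIP | CS(=O)(=O)Oc1ccc(C#C[C@H](c3c(O[Si](C)(C)C(C)(C)C)cc(OCc5ccccc5)cc3OCc5ccccc5)c3c(OCc5ccccc5)cc(OCc5ccccc5)c(CC#Cc4ccc(OS(C)(=O)=O)c(OCc5ccccc5)c4)c3O)cc1 | intermediate
16 | 15 with the ring D phenol as acetate, C4 (S) by CIP | CS(=O)(=O)Oc1ccc(C#C[C@H](c3c(O[Si](C)(C)C(C)(C)C)cc(OCc5ccccc5)cc3OCc5ccccc5)c3c(OCc5ccccc5)cc(OCc5ccccc5)c(CC#Cc4ccc(OS(C)(=O)=O)c(OCc5ccccc5)c4)c3OC(C)=O)cc1 | intermediate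
17 | (Z,Z)-diene, C4 (S) by CIP: both alkynes of 16 reduced to Z-alkenes | CS(=O)(=O)Oc1ccc(/C=C\[C@H](c3c(O[Si](C)(C)C(C)(C)C)cc(OCc5ccccc5)cc3OCc5ccccc5)c3c(OCc5ccccc5)cc(OCc5ccccc5)c(C/C=C\c4ccc(OS(C)(=O)=O)c(OCc5ccccc5)c4)c3OC(C)=O)cc1 | intermediate
18 | bis(cis-oxirane): upper oxirane C2 (S), C3 (R); lower oxirane C2' (S), C3' (R); C4 (S) by CIP | CS(=O)(=O)Oc1ccc([C@@H]2O[C@@H]2[C@H](c3c(O[Si](C)(C)C(C)(C)C)cc(OCc5ccccc5)cc3OCc5ccccc5)c3c(OCc5ccccc5)cc(OCc5ccccc5)c(C[C@H]4O[C@H]4c6ccc(OS(C)(=O)=O)c(OCc5ccccc5)c6)c3OC(C)=O)cc1 | intermediate
19 | 18 with the ring A phenol free (all centres spatially as in 18) | CS(=O)(=O)Oc1ccc([C@@H]2O[C@@H]2[C@H](c3c(O)cc(OCc5ccccc5)cc3OCc5ccccc5)c3c(OCc5ccccc5)cc(OCc5ccccc5)c(C[C@H]4O[C@H]4c6ccc(OS(C)(=O)=O)c(OCc5ccccc5)c6)c3OC(C)=O)cc1 | intermediate (not isolated)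
20 | (2R,3R,4R)-5,7-bis(benzyloxy)-2-[4-(mesyloxy)phenyl]flavan-3-ol with ring D on C4 (O1' acetate) and the lower oxirane (C2' S, C3' R) | CS(=O)(=O)Oc1ccc([C@H]2Oc3cc(OCc5ccccc5)cc(OCc5ccccc5)c3[C@H](c3c(OCc5ccccc5)cc(OCc5ccccc5)c(C[C@H]4O[C@H]4c6ccc(OS(C)(=O)=O)c(OCc5ccccc5)c6)c3OC(C)=O)[C@H]2O)cc1 | intermediate
21 | 20 with the ring D phenol free (all centres spatially as in 20) | CS(=O)(=O)Oc1ccc([C@H]2Oc3cc(OCc5ccccc5)cc(OCc5ccccc5)c3[C@H](c3c(OCc5ccccc5)cc(OCc5ccccc5)c(C[C@H]4O[C@H]4c6ccc(OS(C)(=O)=O)c(OCc5ccccc5)c6)c3O)[C@H]2O)cc1 | intermediate (not isolated)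
22 | 5,7-di-O-benzyl-4'-O-mesyl-epiafzelechin-(4β→8)-5,7,3'-tri-O-benzyl-4'-O-mesyl-epicatechin (2R,3R,4R; 2'R,3'R) | CS(=O)(=O)Oc1ccc([C@H]2Oc3cc(OCc5ccccc5)cc(OCc5ccccc5)c3[C@H](c3c(OCc5ccccc5)cc(OCc5ccccc5)c4c3O[C@H](c3ccc(OS(C)(=O)=O)c(OCc5ccccc5)c3)[C@H](O)C4)[C@H]2O)cc1 | intermediate
23 | 5,7-di-O-benzyl-epiafzelechin-(4β→8)-5,7,3'-tri-O-benzyl-epicatechin (2R,3R,4R; 2'R,3'R) | Oc1ccc([C@H]2Oc3cc(OCc5ccccc5)cc(OCc5ccccc5)c3[C@H](c3c(OCc5ccccc5)cc(OCc5ccccc5)c4c3O[C@H](c3ccc(O)c(OCc5ccccc5)c3)[C@H](O)C4)[C@H]2O)cc1 | intermediate
24 | (-)-epiafzelechin-(4β→8)-(-)-epicatechin (2R,3R,4R; 2'R,3'R) | Oc1ccc([C@H]2Oc3cc(O)cc(O)c3[C@H](c3c(O)cc(O)c4c3O[C@H](c3ccc(O)c(O)c3)[C@H](O)C4)[C@H]2O)cc1 | target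

## Step count and least certain steps

Total step count: 17. Longest linear sequence: 13 steps (steps 1, 2, 5, 6, 9–17 from 1; equally steps 3–6, 9–17 from 4).

**Step 13 (key step).** The most likely failures are slow or poorly face-selective oxygen transfer at the upper alkene, whose two faces each lie under a trioxygenated ring, and rotation in the benzylic radical before ring closure, which would leak Z-alkene into trans-oxirane. The fallback sets out from 17 and comes back at 18. The oxidant is aqueous H2O2 with the di-μ-oxo salalen complex of tetravalent titanium, made from Ti(Oi-Pr)4 and the salalen ligand of trans-1,2-diaminocyclohexane, in the ligand antipode that gives the benzylic-S oxiranes. Oxygen is transferred in a concerted way from a titanium-bound hydroperoxide with no radical intermediate, so the alkene geometry is kept, and Z-aryl alkenes are the best substrates of this catalyst class. It makes no new compound.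

**Step 9.** The most likely failures are insufficient enantioselectivity at the tetra-ortho-substituted methine, and loss of material by self-condensation of 12 or by attack through the para carbon of 9. The fallback replaces catalysis by resolution. It sets out from 12 and 9: an achiral acid (diphenyl phosphate, CH2Cl2) gives the racemic bisphenol F1, and TBSCl/imidazole gives the racemic ring A silyl ether F2. Acylation of the ring D phenol with (1S)-camphanic chloride (Et3N, DMAP) gives two diastereomeric esters, which are separated by chromatography or crystallisation: the camphanate with the required C4 configuration F3 and its C4 epimer F4, which is set aside. Hydrazine hydrate cleaves the aryl ester of F3, and the route is rejoined at 15.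

**Step 15.** The most likely failure is ring closure through the wrong carbon: 5-exo attack of O1' at C3', which is unhindered in the lower unit, in competition with 6-endo attack at benzylic C2'. The fallback takes the regiochemistry away from the oxirane opening. It sets out from 20: CO2 with N,N'-bis(salicylidene)ethylenediaminoaluminium chloride and Bu4NBr turns the oxirane into the cis-cyclic carbonate F5 with retention at both carbons (bromide opens, the carbonate oxygen displaces bromide at the same carbon). K2CO3 in MeOH then removes carbonate and acetate to give the diol with free ring D phenol F6. Mitsunobu cyclisation (PPh3, DIAD, THF) lets the phenol displace the activated benzylic hydroxyl with inversion, and the route is rejoined at 22.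

**Step 6.** The most likely failures are C-alkylation of the electron-rich ring by the benzylic cation (oligomers) and hydride delivery to the distal alkyne carbon (allene). The fallback changes the order of bond formation. It sets out from 3: ionic hydrogenation of 3 itself (Et3SiH, TFA), whose cation is not conjugated to a second aryl group, gives 3,5-bis(benzyloxy)-2-(prop-2-yn-1-yl)phenol F7. Sonogashira coupling of F7 with 6 under the conditions of step 5 rejoins the route at 9.

**Step 16.** The most likely failure is attack of the amide base on the doubly benzylic C4–H or opening of the pyran by elimination, which would lead to epimerisation, besides incomplete cleavage. The fallback sets out from 22 and comes back at 23. LiAlH4 in THF (0 °C to rt) cleaves the aryl sulfonates by hydride attack at sulfur with loss of the phenoxide; no carbon acid is deprotonated and benzyl ethers are inert. It makes no new compound.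

## Further compounds

F0 | step 13 | none | none
F1 | step 9 | racemic bisphenol bis-alkyne (14 without defined C4) | CS(=O)(=O)Oc1ccc(C#CC(c3c(O)cc(OCc5ccccc5)cc3OCc5ccccc5)c3c(OCc5ccccc5)cc(OCc5ccccc5)c(CC#Cc4ccc(OS(C)(=O)=O)c(OCc5ccccc5)c4)c3O)cc1
F2 | step 9 | racemic ring A tert-butyldimethylsilyl ether (15 without defined C4) | CS(=O)(=O)Oc1ccc(C#CC(c3c(O[Si](C)(C)C(C)(C)C)cc(OCc5ccccc5)cc3OCc5ccccc5)c3c(OCc5ccccc5)cc(OCc5ccccc5)c(CC#Cc4ccc(OS(C)(=O)=O)c(OCc5ccccc5)c4)c3O)cc1
F3 | step 9 | (1S,4R)-camphanate of 15 at the ring D oxygen, C4 (S) | CS(=O)(=O)Oc1ccc(C#C[C@H](c3c(O[Si](C)(C)C(C)(C)C)cc(OCc5ccccc5)cc3OCc5ccccc5)c3c(OCc5ccccc5)cc(OCc5ccccc5)c(CC#Cc4ccc(OS(C)(=O)=O)c(OCc5ccccc5)c4)c3OC(=O)[C@@]67CC[C@@](C)(C(=O)O6)C7(C)C)cc1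
F4 | step 9 | C4 epimer of F3, C4 (R) | CS(=O)(=O)Oc1ccc(C#C[C@@H](c3c(O[Si](C)(C)C(C)(C)C)cc(OCc5ccccc5)cc3OCc5ccccc5)c3c(OCc5ccccc5)cc(OCc5ccccc5)c(CC#Cc4ccc(OS(C)(=O)=O)c(OCc5ccccc5)c4)c3OC(=O)[C@@]67CC[C@@](C)(C(=O)O6)C7(C)C)cc1
F5 | step 15 | cis-cyclic carbonate from the lower oxirane of 20 (both C–O bonds retained; upper unit and acetate as in 20) | CS(=O)(=O)Oc1ccc([C@H]2Oc3cc(OCc5ccccc5)cc(OCc5ccccc5)c3[C@H](c3c(OCc5ccccc5)cc(OCc5ccccc5)c(C[C@H]4OC(=O)O[C@H]4c6ccc(OS(C)(=O)=O)c(OCc5ccccc5)c6)c3OC(C)=O)[C@H]2O)cc1
F6 | step 15 | lower-unit diol (benzylic carbon S, neighbouring carbon R) with free ring D phenol; upper unit as in 20 | CS(=O)(=O)Oc1ccc([C@H]2Oc3cc(OCc5ccccc5)cc(OCc5ccccc5)c3[C@H](c3c(OCc5ccccc5)cc(OCc5ccccc5)c(C[C@@H](O)[C@@H](O)c6ccc(OS(C)(=O)=O)c(OCc5ccccc5)c6)c3O)[C@H]2O)cc1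
F7 | step 6 | 3,5-bis(benzyloxy)-2-(prop-2-yn-1-yl)phenol | Oc1cc(OCc2ccccc2)cc(OCc2ccccc2)c1CC#C
F0 | step 16 | none | none
A1 | alternative 1 | C2 methyl ketal of the nona-O-benzyl dimer | C(c5ccccc5)Oc1ccc([C@]2(OC)Oc3cc(OCc5ccccc5)cc(OCc5ccccc5)c3[C@H](c3c(OCc5ccccc5)cc(OCc5ccccc5)c4c3O[C@H](c3ccc(OCc5ccccc5)c(OCc5ccccc5)c3)[C@H](OCc5ccccc5)C4)[C@H]2OCc5ccccc5)cc1
A2 | alternative 2 | 5,7-di-O-benzyl-4'-O-mesyl-epiafzelechin carrying a 4β-[2-hydroxy-4,6-bis(benzyloxy)phenyl] group | CS(=O)(=O)Oc1ccc([C@H]2Oc3cc(OCc5ccccc5)cc(OCc5ccccc5)c3[C@H](c3c(O)cc(OCc5ccccc5)cc3OCc5ccccc5)[C@H]2O)cc1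
A3 | alternative 3 | protected upper flavan joined at C4 to a complete ring D with free O1' phenol, two triisopropylsilyl ethers and an α-benzyloxy ketone side chain | C(c5ccccc5)Oc1ccc([C@H]2Oc3cc(OCc5ccccc5)cc(OCc5ccccc5)c3[C@H](c3c(O[Si](C(C)C)(C(C)C)C(C)C)cc(O[Si](C(C)C)(C(C)C)C(C)C)c(C[C@@H](OCc5ccccc5)C(=O)c4ccc(OCc5ccccc5)c(OCc5ccccc5)c4)c3O)[C@H]2OCc5ccccc5)cc1
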